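How high does target stand in the flask, and when?

| setting | gamma | zeta | flask |
|---|---|---|---|
| starting material | 0.20 M | 0.45 M | 0.30 M |
| remark | run made earlier | run made earlier |  |
| time |  |  | 30 min |

| run | time / min | target / % | starting material / % |
|---|---|---|---|
| gamma | 0.333 | 28.5 | 64.7 |
| gamma | 0.833 | 40.3 | 44.4 |
| gamma | 2.50 | 34.1 | 27.1 |
| gamma | 6.00 | 19.0 | 18.1 |
| gamma | 15.0 | 7.5 | 12.4 |
| gamma | 40.0 | 3.0 | 7.7 |
| zeta | 0.333 | 44.1 | 46.5 |
| zeta | 0.833 | 56.3 | 25.7 |
| zeta | 2.50 | 54.5 | 13.5 |
| zeta | 6.00 | 31.2 | 10.9 |
| zeta | 15.0 | 6.3 | 7.7 |
| zeta | 40.0 | 1.3 | 3.9 |

(scatter of a reading: 1 percentage point)

1. time up to 30 min at which target stands highest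
2. the amount of target, in percent of the starting material charged, at that time

- a species is counted by the starting material in it: one target or self-condensation product or crystals counts as two
- a species is counted by the starting material in it: one side product counts as three
- amounts and yields of target count crystals too
- given per volume of solution although it is solid: crystals
- on the list of suspects stand: 2 starting material -> self-condensation product; crystals <-> target; starting material + target -> side product; 2 starting material <-> target

I assume that 2 starting material <-> target stands at its equilibrium and reckon with what that leaves free. In the gamma run the quotient [target]/[starting material]² reads 11.6 /M at 2.50 min. At the same time in the zeta run, with 60.8 mM starting material, this quotient allows 42.8 mM of dissolved target, yet 123 mM is found, and I read the excess as crystals.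

Early in the gamma run the reciprocal of [starting material] climbs by 8.19 /M/min. The gap in its balance, booked as side product, gives 3.53 /M/min for starting material + target. I set net making equal to this drain in the flask, with dissolved target held at the limit from the start. That puts the peak at 82.0 mM starting material, at 1.08 min. Side product is then 24.0 %, so the balance, in which I neglect self-condensation product, leaves 48.7 % target.

The weak link is the quotient, a single reading. The reading at 6.00 min gives 14.5 /M, and the mean of the two, 13.1 /M, raises the dissolved ceiling, my estimate of the solubility of target, to 48.2 mM. The same chain now gives 85.0 mM starting material and 26.2 % side product. I commit to 45.5 % target at 1.03 min.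

The forecast stands later and higher than my reckoning, at 1.3 min and 49 %, “perhaps with some crystal help”.

The flask peaks at 1.10 min with 46.3 % target.

    2 starting material → self-condensation product (k = 5.20 × 10⁻⁵ /M/s)
    crystals ⇌ target, rate k2*(cs2 - [target]) while solid is left; crystals form when [target] > cs2 (solubility = 49.0 mM, k = 4.20 /s)
    starting material + target → side product (k = 0.0600 /M/s)
    2 starting material ⇌ target (K = 13.0 /M, k = 0.0650 /M/s)

At that time the flask holds 49.0 mM of dissolved target, beside my ceiling of 48.2 mM. At 0.210 min dissolved target is made 4.60 times as fast as it is used up, each step taken net and going into its other forms counted as use; at 30.0 min that ratio is 0.305, and the time of the peak lies between. In the same flask charged with 1.2 M starting material, crystals are present at 30.0 min, and the ceiling gives 8.03 % of that neighbour's charge as dissolved target; in percent of its charge, that neighbour ends with 14.3 % target, crystals counted, and 6.18 % crystals, a difference of 8.12 %.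

(The readings are calculated with constants of no real substance; the scatter is artificial.)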